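**Retrosynthetic overview**
1. Locants follow elemane numbering. The ring is C5–C6–C7–C8–C9–C10: C10 = quaternary CH3/vinyl carbon, C9 = CH2, C8 = acyloxy carbon, C7 carries C11(=C13H2)C12O2H, C6 = CHOH, C5 carries C4(=C3H2)C15H2OH. Target ⇐ Pinnick oxidation of enal 36 ⇐ acylation of cyclohexanol 27 with the (Z)-acid 33.
2. Enabling feature: inside the cyclohexane ring the carbinol carbon C8 is bonded to ring carbon C7, which carries the exocyclic alkene C11=C13. This homoallylic alcohol is the retron of an allylboration, and C7 is flanked by the oxygenated ring carbon C6, whose allylic strain steers the face.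
3. Key disconnection: ring bond C7–C8 together with C11–C13. The acyclic (Z)-iodoalkene aldehyde 24 and the one-carbon unit IZnCH2Bpin undergo a cross-coupling / intramolecular allylboration cascade. This closes the only ring, and it is formed last.
4. 24 ⇐ ynone 19 (C6 by asymmetric transfer hydrogenation, Z-iodide by hydroxyl-directed hydroalumination) ⇐ acid 14 + 3,3-diethoxypropyne 17.
5. 14 (C5 and C10) ⇐ enantioselective boron Ireland–Claisen rearrangement of the achiral ester 11 ⇐ allylic alcohol 5 (from but-3-yn-1-ol) + acid 10 (from 2-methylenepropane-1,3-diol).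

Key step: step 14

Assumption: the (S,S)-configured bromoborane of step 7 is taken to give the (5S,10R) acid. The sense of induction has to be confirmed on the first batch, and the equally available (R,R)-reagent is used if it proves opposite.

**Step 1**
Reactants: 1 but-3-yn-1-ol
Product: 2 (but-3-yn-1-yloxy)triethylsilane
Conditions: TESCl, imidazole, CH2Cl2, 0 °C → rt
Reagents that add atoms: chlorotriethylsilane CC[Si](Cl)(CC)CC
Why: Imidazole-promoted silylation masks the future C8 oxygen as a primary TES ether, which can later be oxidised directly to the aldehyde.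

**Step 2**
Reactants: 2 (but-3-yn-1-yloxy)triethylsilane
Product: 5 (E)-3-methyl-5-(triethylsilyloxy)pent-2-en-1-ol, via alkenylalane 3 (not isolated), via lithium alanate 4 (not isolated)
Conditions: Me3Al, Cp2ZrCl2 (20 mol %), CH2Cl2, 0 °C → rt; n-BuLi, THF, −78 °C; (CH2O)n, −78 °C → rt; aq. Rochelle salt
Reagents that add atoms: trimethylaluminium C[Al](C)C; formaldehyde (from paraformaldehyde) C=O
Why: Zr-catalysed syn-carboalumination of the terminal alkyne (Negishi carboalumination) fixes the E-trisubstituted C10=C1 alkene, and the alanate is hydroxymethylated with retention of geometry.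

**Step 3**
Reactants: 6 2-methylenepropane-1,3-diol
Product: 7 2-{[(tert-butyldimethylsilyl)oxy]methyl}prop-2-en-1-ol
Conditions: NaH (1 equiv), THF, rt; TBSCl
Reagents that add atoms: tert-butyldimethylsilyl chloride CC(C)(C)[Si](C)(C)Cl
Why: Monosilylation of a symmetrical diol through its sparingly soluble monosodium alkoxide differentiates the two equivalent hydroxyl groups.

**Step 4**
Reactants: 7 2-{[(tert-butyldimethylsilyl)oxy]methyl}prop-2-en-1-ol
Product: 8 {[2-(bromomethyl)prop-2-en-1-yl]oxy}(tert-butyl)dimethylsilane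
Conditions: CBr4, PPh3, CH2Cl2, 0 °C
Reagents that add atoms: carbon tetrabromide BrC(Br)(Br)Br
Why: The Appel reaction converts the primary allylic alcohol into the bromide under neutral conditions that leave the allylic TBS ether intact.

**Step 5**
Reactants: 8 {[2-(bromomethyl)prop-2-en-1-yl]oxy}(tert-butyl)dimethylsilane
Product: 10 3-{[(tert-butyldimethylsilyl)oxy]methyl}but-3-enoic acid, via allylzinc bromide 9 (not isolated)
Conditions: Zn dust, LiCl, THF, 0 °C; CO2 (1 atm), 0 °C → rt; cold dilute HCl
Reagents that add atoms: carbon dioxide O=C=O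
Why: LiCl-assisted zinc insertion gives an allylzinc with two equivalent CH2 termini, and its carboxylation delivers the β,γ-unsaturated acid without any base that could move the alkene into conjugation.

**Step 6**
Reactants: 5 (E)-3-methyl-5-(triethylsilyloxy)pent-2-en-1-ol; 10 3-{[(tert-butyldimethylsilyl)oxy]methyl}but-3-enoic acid
Product: 11 (E)-3-methyl-5-(triethylsilyloxy)pent-2-en-1-yl 3-{[(tert-butyldimethylsilyl)oxy]methyl}but-3-enoate
Conditions: DCC, DMAP (5 mol %), CH2Cl2, 0 °C
Reagents that add atoms: none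
Why: Steglich esterification at low temperature with little DMAP joins the two achiral halves without deconjugated-to-conjugated isomerisation.

**Step 7**
Reactants: 11 (E)-3-methyl-5-(triethylsilyloxy)pent-2-en-1-yl 3-{[(tert-butyldimethylsilyl)oxy]methyl}but-3-enoate
Product: 14 (2S,3R)-2-[3-(tert-butyldimethylsilyloxy)prop-1-en-2-yl]-3-methyl-3-[2-(triethylsilyloxy)ethyl]pent-4-enoic acid, via boron ketene acetal 12 (not isolated), via acyloxyborane 13 (not isolated)
Conditions: (S,S)-bromoborane [from (S,S)-N,N'-bis(3,5-bis(trifluoromethyl)benzenesulfonyl)-1,2-diphenylethylenediamine + BBr3, CH2Cl2, volatiles removed], Et3N, toluene/hexane, −78 °C; then −20 → 4 °C; pH 5 buffer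
Reagents that add atoms: none
Why: Soft enolisation with Et3N in a non-polar medium gives the E(O) boron ketene acetal, which rearranges through a chair transition state (enantioselective boron variant of the Ireland–Claisen rearrangement); E-alkene plus E(O)-enolate set the C5/C10 relative configuration (side chain trans to vinyl), and the C2-symmetric sulfonamide ligand on boron selects the enantiotopic face pair.

**Step 8**
Reactants: 14 (2S,3R)-2-[3-(tert-butyldimethylsilyloxy)prop-1-en-2-yl]-3-methyl-3-[2-(triethylsilyloxy)ethyl]pent-4-enoic acid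
Product: 16 N-methoxy-N-methylamide of 14 (5S,10R), via acid chloride 15 (not isolated)
Conditions: 1-chloro-N,N,2-trimethylprop-1-en-1-amine, CH2Cl2, 0 °C; MeNH(OMe)·HCl, pyridine, 0 °C → rt
Reagents that add atoms: N,O-dimethylhydroxylamine hydrochloride CNOC.Cl
Why: Neutral acid chloride formation with an α-chloroenamine followed by aminolysis gives the Weinreb amide of a hindered acid without acid loss of silyl ethers or epimerisation at C5.

**Step 9**
Reactants: 16 N-methoxy-N-methylamide of 14; 17 3,3-diethoxyprop-1-yne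
Product: 19 (5S,6R)-5-[3-(tert-butyldimethylsilyloxy)prop-1-en-2-yl]-1,1-diethoxy-6-methyl-6-[2-(triethylsilyloxy)ethyl]oct-7-en-2-yn-4-one, via lithium acetylide 18 (not isolated)
Conditions: 17, n-BuLi, THF, −78 °C; then 16, −78 → 0 °C; aq. NH4Cl
Reagents that add atoms: none
Why: Addition of a slim acetylide to the Weinreb amide stops at the chelated tetrahedral adduct and releases the ynone only on work-up, bringing in C7, C11 and C12 with C12 at the aldehyde oxidation level.

**Step 10**
Reactants: 19 ynone (5S,10R)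
Product: 20 (4R,5S,6R)-5-[3-(tert-butyldimethylsilyloxy)prop-1-en-2-yl]-1,1-diethoxy-6-methyl-6-[2-(triethylsilyloxy)ethyl]oct-7-en-2-yn-4-ol
Conditions: Ru[(R,R)-TsDPEN](p-cymene) (preformed 16-electron complex, 5 mol %), i-PrOH, rt
Reagents that add atoms: none
Why: Base-free Ru–TsDPEN asymmetric transfer hydrogenation of an alkynyl ketone sets 6R under catalyst control, and this is matched with the Felkin–Anh preference of the substrate (hydride anti to the quaternary C10 group).

**Step 11**
Reactants: 20 propargylic alcohol (5S,6R,10R)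
Product: 22 (2Z,4R,5S,6R)-5-[3-(tert-butyldimethylsilyloxy)prop-1-en-2-yl]-1,1-diethoxy-2-iodo-6-methyl-6-[2-(triethylsilyloxy)ethyl]octa-2,7-dien-4-ol, via cyclic alanate 21 (not isolated)
Conditions: Red-Al, THF, 0 °C → rt; EtOAc; I2, −78 → 0 °C; aq. Na2S2O3/NaHCO3
Reagents that add atoms: iodine II
Why: Hydroxyl-directed trans-hydroalumination delivers hydride to C7 and places aluminium on C11 in a five-membered alanate, and iodinolysis with retention gives the iodide cis to C6.

**Step 12**
Reactants: 22 (Z)-iodoalkenol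
Product: 23 C6 triethylsilyl ether of 22
Conditions: TESCl, imidazole, DMAP (cat.), DMF, rt → 40 °C
Reagents that add atoms: chlorotriethylsilane CC[Si](Cl)(CC)CC
Why: Imidazole-mediated silylation protects the hindered allylic alcohol under conditions that, unlike silyl triflate/pyridine-base mixtures, do not touch the diethyl acetal.

**Step 13**
Reactants: 23 bis-TES ether
Product: 24 (3R,4S,5R,6Z)-4-[3-(tert-butyldimethylsilyloxy)prop-1-en-2-yl]-3-ethenyl-8,8-diethoxy-7-iodo-3-methyl-5-(triethylsilyloxy)oct-6-enal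
Conditions: (COCl)2, DMSO, CH2Cl2, −78 → −40 °C; Et3N, −78 °C → rt
Reagents that add atoms: none
Why: Under Swern conditions the activated sulfonium species attacks the least hindered silyl ether oxygen, so the primary TES ether is oxidised directly to the aldehyde while the secondary TES ether, the primary TBS ether, the acetal and the iodide persist.

**Step 14**
Reactants: 24 (Z)-iodoalkene aldehyde
Product: 27 (1R,2R,3R,4S,5R)-4-[3-(tert-butyldimethylsilyloxy)prop-1-en-2-yl]-2-(3,3-diethoxyprop-1-en-2-yl)-5-ethenyl-5-methyl-3-(triethylsilyloxy)cyclohexan-1-ol, via allylboronate aldehyde 25 (not isolated), via cyclohexyl borate 26 (not isolated)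
Conditions: IZnCH2Bpin (from ICH2Bpin, Zn dust, THF, rt; excess), Pd(PPh3)4 (5 mol %), THF, rt → 40 °C; pH 7 buffer
Reagents that add atoms: 2-(iodomethyl)-4,4,5,5-tetramethyl-1,3,2-dioxaborolane ICB1OC(C)(C)C(C)(C)O1
Why: Pd(0) inserts into the C–I bond, the (boryl)methylzinc iodide transmetalates and reductive elimination with retention (Negishi coupling) gives allylboronate 25 with CH2Bpin cis to C6, whereupon boron binds the tethered aldehyde and C7 attacks C8 through a closed six-membered Zimmerman–Traxler array while the C13–B bond turns into the C11=C13 methylene and a B–O8 bond. The closest known reaction types are the cross-coupling of (dialkoxyboryl)methylzinc reagents with ω-oxo-1-haloalkenes followed by spontaneous ring closure, and the stereospecific cyclisation of Z-configured ω-oxo-allylboronates to cis-2-alkenylcyclohexanols. The cyclohexane is closed in a 6-exo-trig mode at the aldehyde carbon (C=O and C7=C11 both exocyclic to the forming ring), with carbocycle and boron chair fused like a cis-decalin. C8 is fixed relative to C7 by the alkene geometry, because the substituent cis to CH2B (C6) must be axial in the boron chair, which places O8 axial and C11 equatorial on the new ring, i.e. cis. C7 is fixed relative to C6 by A(1,3) strain, since H6 eclipses the C7=C11 bond, the tether delivers the aldehyde to the face anti to OTES and O6/C11 end up trans-diequatorial, whereas the other cis array would put the C5 and C7 side chains 1,3-diaxial or stack O6, O8 and the C10 methyl group on one face. The step needs the coupling to outrun zinc addition to the aldehyde and 5-exo carbopalladation of the C5 side-chain alkene (secured by an excess of a fast-transmetalating but carbonyl-inert zinc reagent near room temperature) and attack on the aldehyde instead of the acetal (secured by the absence of a strong Lewis acid).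

**Step 15**
Reactants: 28 diphenyl phosphite; 29 tert-butyl 2-bromopropanoate
Product: 30 tert-butyl 2-(diphenoxyphosphoryl)propanoate (racemic)
Conditions: NaH, THF, 0 °C; then 29, 0 °C → rt
Reagents that add atoms: none
Why: Michaelis–Becker alkylation of the sodium phosphite with an activated secondary bromide gives the diaryl phosphonate, whose stereocentre is lost in the next step.

**Step 16**
Reactants: 30 tert-butyl 2-(diphenoxyphosphoryl)propanoate; 31 2-oxoethyl acetate
Product: 32 tert-butyl (Z)-4-acetoxy-2-methylbut-2-enoate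
Conditions: NaH, THF, −78 °C; then 31, −78 → 0 °C
Reagents that add atoms: none
Why: The Horner–Wadsworth–Emmons reaction with an electron-poor diaryl phosphonate collapses under kinetic control and gives the Z-trisubstituted enoate with the acetate already in place, so a free Z-γ-hydroxy ester that would lactonise is never formed.

**Step 17**
Reactants: 32 tert-butyl (Z)-4-acetoxy-2-methylbut-2-enoate
Product: 33 (Z)-4-acetoxy-2-methylbut-2-enoic acid
Conditions: TFA, CH2Cl2, 0 °C → rt; used at once
Reagents that add atoms: none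
Why: Acidolysis of the tert-butyl ester (E1 loss of isobutene) frees the acid without touching the acetate or the alkene geometry.

**Step 18**
Reactants: 27 cyclohexanol; 33 (Z)-4-acetoxy-2-methylbut-2-enoic acid
Product: 35 C8 (Z)-4-acetoxy-2-methylbut-2-enoate of 27 (5S,6R,7R,8R,10R), via mixed anhydride 34 (not isolated)
Conditions: 2,4,6-trichlorobenzoyl chloride, Et3N, toluene, rt; then 27, DMAP, 0 °C → rt
Reagents that add atoms: none
Why: Yamaguchi esterification through the hindered aryl mixed anhydride is the established way to acylate secondary alcohols with angelate-type Z-acids while keeping the geometry, and C8-OH is the only free hydroxyl group.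

**Step 19**
Reactants: 35 fully protected ester
Product: 36 enal diol (5S,6R,7S,8R,10R): 35 with C12 as CHO and free C6-OH and C15-OH
Conditions: 48 % aq. HF, MeCN, 0 °C → rt
Reagents that add atoms: water O
Why: One mild aqueous acid/fluoride treatment cleaves both silyl ethers and hydrolyses the readily ionised 2-alkenyl acetal, leaving the ester, the allylic acetate and all stereocentres untouched.

**Step 20**
Reactants: 36 enal diol
Product: 37 target, (5S,6R,7S,8R,10R)-8-[(Z)-4-acetoxy-2-methylbut-2-enoyloxy]-6,15-dihydroxyelema-1,3,11(13)-trien-12-oic acid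
Conditions: NaClO2, NaH2PO4, 2-methyl-2-butene, t-BuOH/H2O, 0 °C → rt
Reagents that add atoms: sodium chlorite [Na+].[O-]Cl=O
Why: Pinnick oxidation converts the enal into the acrylic acid in a buffered medium that tolerates free alcohols, alkenes and esters, so the acid appears only in the last step and is never exposed to conditions that favour lactonisation onto C6-OH.

**Compound list**
1 | but-3-yn-1-ol | C#CCCO | starting material
2 | (but-3-yn-1-yloxy)triethylsilane | C#CCCO[Si](CC)(CC)CC | intermediate
3 | dimethyl[(E)-2-methyl-4-(triethylsilyloxy)but-1-en-1-yl]alane | C[Al](C)/C=C(C)/CCO[Si](CC)(CC)CC | intermediate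
4 | lithium butyl(dimethyl)[(E)-2-methyl-4-(triethylsilyloxy)but-1-en-1-yl]alanate | [Li+].CCCC[Al-](C)(C)/C=C(C)/CCO[Si](CC)(CC)CC | intermediate
5 | (E)-3-methyl-5-(triethylsilyloxy)pent-2-en-1-ol | OC/C=C(C)/CCO[Si](CC)(CC)CC | intermediate
6 | 2-methylenepropane-1,3-diol | C=C(CO)CO | starting material
7 | 2-{[(tert-butyldimethylsilyl)oxy]methyl}prop-2-en-1-ol | C=C(CO)CO[Si](C)(C)C(C)(C)C | intermediate
8 | {[2-(bromomethyl)prop-2-en-1-yl]oxy}(tert-butyl)dimethylsilane | C=C(CBr)CO[Si](C)(C)C(C)(C)C | intermediate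
9 | 2-{[(tert-butyldimethylsilyl)oxy]methyl}allylzinc bromide | Br[Zn]CC(=C)CO[Si](C)(C)C(C)(C)C | intermediate
10 | 3-{[(tert-butyldimethylsilyl)oxy]methyl}but-3-enoic acid | OC(=O)CC(=C)CO[Si](C)(C)C(C)(C)C | intermediate
11 | (E)-3-methyl-5-(triethylsilyloxy)pent-2-en-1-yl 3-{[(tert-butyldimethylsilyl)oxy]methyl}but-3-enoate | CC[Si](CC)(CC)OCC/C(C)=C/COC(=O)CC(=C)CO[Si](C)(C)C(C)(C)C | intermediate
12 | E(O) boron ketene acetal of 11 with the (S,S)-diazaborolidine (side chain cis to the allyloxy oxygen) | CC[Si](CC)(CC)OCC/C(C)=C/CO/C(OB1N(S(=O)(=O)c2cc(cc(c2)C(F)(F)F)C(F)(F)F)[C@@H](c2ccccc2)[C@H](c2ccccc2)N1S(=O)(=O)c1cc(cc(c1)C(F)(F)F)C(F)(F)F)=C\C(=C)CO[Si](C)(C)C(C)(C)C | intermediate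
13 | (S,S)-diazaborolidinyl carboxylate of 14 | O=C(OB1N(S(=O)(=O)c2cc(cc(c2)C(F)(F)F)C(F)(F)F)[C@@H](c2ccccc2)[C@H](c2ccccc2)N1S(=O)(=O)c1cc(cc(c1)C(F)(F)F)C(F)(F)F)[C@H](C(=C)CO[Si](C)(C)C(C)(C)C)[C@@](C)(C=C)CCO[Si](CC)(CC)CC | intermediate
14 | (2S,3R)-2-[3-(tert-butyldimethylsilyloxy)prop-1-en-2-yl]-3-methyl-3-[2-(triethylsilyloxy)ethyl]pent-4-enoic acid | OC(=O)[C@H](C(=C)CO[Si](C)(C)C(C)(C)C)[C@@](C)(C=C)CCO[Si](CC)(CC)CC | intermediate
15 | acid chloride of 14 | ClC(=O)[C@H](C(=C)CO[Si](C)(C)C(C)(C)C)[C@@](C)(C=C)CCO[Si](CC)(CC)CC | intermediate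
16 | N-methoxy-N-methylamide of 14 | CON(C)C(=O)[C@H](C(=C)CO[Si](C)(C)C(C)(C)C)[C@@](C)(C=C)CCO[Si](CC)(CC)CC | intermediate
17 | 3,3-diethoxyprop-1-yne | C#CC(OCC)OCC | starting material
18 | (3,3-diethoxyprop-1-yn-1-yl)lithium | [Li]C#CC(OCC)OCC | intermediate
19 | (5S,6R)-5-[3-(tert-butyldimethylsilyloxy)prop-1-en-2-yl]-1,1-diethoxy-6-methyl-6-[2-(triethylsilyloxy)ethyl]oct-7-en-2-yn-4-one | CCOC(OCC)C#CC(=O)[C@H](C(=C)CO[Si](C)(C)C(C)(C)C)[C@@](C)(C=C)CCO[Si](CC)(CC)CC | intermediate
20 | (4R,5S,6R)-propargylic alcohol from 19 | CCOC(OCC)C#C[C@H](O)[C@H](C(=C)CO[Si](C)(C)C(C)(C)C)[C@@](C)(C=C)CCO[Si](CC)(CC)CC | intermediate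
21 | sodium five-membered oxa-alanate (Al on C11 and O6, two 2-methoxyethoxy ligands) | [Na+].COCCO[Al-]1(OCCOC)O[C@@H](C=C1C(OCC)OCC)[C@H](C(=C)CO[Si](C)(C)C(C)(C)C)[C@@](C)(C=C)CCO[Si](CC)(CC)CC | intermediate
22 | (2Z,4R,5S,6R)-iodoalkenol | CCOC(OCC)/C(I)=C/[C@H](O)[C@H](C(=C)CO[Si](C)(C)C(C)(C)C)[C@@](C)(C=C)CCO[Si](CC)(CC)CC | intermediate
23 | C6 triethylsilyl ether of 22 | CCOC(OCC)/C(I)=C/[C@H](O[Si](CC)(CC)CC)[C@H](C(=C)CO[Si](C)(C)C(C)(C)C)[C@@](C)(C=C)CCO[Si](CC)(CC)CC | intermediate
24 | (3R,4S,5R,6Z)-4-[3-(tert-butyldimethylsilyloxy)prop-1-en-2-yl]-3-ethenyl-8,8-diethoxy-7-iodo-3-methyl-5-(triethylsilyloxy)oct-6-enal | CCOC(OCC)/C(I)=C/[C@H](O[Si](CC)(CC)CC)[C@H](C(=C)CO[Si](C)(C)C(C)(C)C)[C@@](C)(C=C)CC=O | intermediate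
25 | allylboronate aldehyde (24 with CH2Bpin in place of I, cis to C6; C5, C6, C10 unchanged) | CCOC(OCC)/C(CB1OC(C)(C)C(C)(C)O1)=C/[C@H](O[Si](CC)(CC)CC)[C@H](C(=C)CO[Si](C)(C)C(C)(C)C)[C@@](C)(C=C)CC=O | intermediate
26 | O8-pinacolboryl derivative of 27 | C=C[C@@]1(C)C[C@@H](OB2OC(C)(C)C(C)(C)O2)[C@@H](C(=C)C(OCC)OCC)[C@H](O[Si](CC)(CC)CC)[C@@H]1C(=C)CO[Si](C)(C)C(C)(C)C | intermediate
27 | (1R,2R,3R,4S,5R)-4-[3-(tert-butyldimethylsilyloxy)prop-1-en-2-yl]-2-(3,3-diethoxyprop-1-en-2-yl)-5-ethenyl-5-methyl-3-(triethylsilyloxy)cyclohexan-1-ol | C=C[C@@]1(C)C[C@@H](O)[C@@H](C(=C)C(OCC)OCC)[C@H](O[Si](CC)(CC)CC)[C@@H]1C(=C)CO[Si](C)(C)C(C)(C)C | intermediate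
28 | diphenyl phosphite | O=[PH](Oc1ccccc1)Oc1ccccc1 | starting material
29 | tert-butyl 2-bromopropanoate | CC(Br)C(=O)OC(C)(C)C | starting material
30 | tert-butyl 2-(diphenoxyphosphoryl)propanoate (racemic) | CC(C(=O)OC(C)(C)C)P(=O)(Oc1ccccc1)Oc1ccccc1 | intermediate
31 | 2-oxoethyl acetate | CC(=O)OCC=O | starting material
32 | tert-butyl (Z)-4-acetoxy-2-methylbut-2-enoate | CC(C)(C)OC(=O)/C(C)=C\COC(C)=O | intermediate
33 | (Z)-4-acetoxy-2-methylbut-2-enoic acid | OC(=O)/C(C)=C\COC(C)=O | intermediate
34 | (Z)-4-acetoxy-2-methylbut-2-enoic 2,4,6-trichlorobenzoic anhydride | O=C(OC(=O)/C(C)=C\COC(C)=O)c1c(Cl)cc(Cl)cc1Cl | intermediate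
35 | C8 (Z)-4-acetoxy-2-methylbut-2-enoate of 27 | C=C[C@@]1(C)C[C@@H](OC(=O)/C(C)=C\COC(C)=O)[C@@H](C(=C)C(OCC)OCC)[C@H](O[Si](CC)(CC)CC)[C@@H]1C(=C)CO[Si](C)(C)C(C)(C)C | intermediate
36 | enal diol (C12 aldehyde, free C6-OH and C15-OH) | C=C[C@@]1(C)C[C@@H](OC(=O)/C(C)=C\COC(C)=O)[C@@H](C(=C)C=O)[C@H](O)[C@@H]1C(=C)CO | intermediate
37 | (5S,6R,7S,8R,10R)-8-[(Z)-4-acetoxy-2-methylbut-2-enoyloxy]-6,15-dihydroxyelema-1,3,11(13)-trien-12-oic acid | C=C[C@@]1(C)C[C@@H](OC(=O)/C(C)=C\COC(C)=O)[C@@H](C(=C)C(=O)O)[C@H](O)[C@@H]1C(=C)CO | target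

**Total step count:** 20
**Longest linear sequence:** 15 steps (3, 4, 5, 6–14, 18, 19, 20)

**Steps most likely to fail**

Step 7.
- Leakage between E(O) and Z(O) enolisation of the unusually acidic vinylogous ester could erode the diastereo- and enantiocontrol.
- A slow [3,3] shift onto the fully substituted alkene terminus could open a boat pathway.
- The Lewis-acidic boron reagent could interfere with the silyl ethers.
- Fallback, from 11 back to 20:
  - The ester is enolised with LDA in THF at −78 °C and silylated with TMSCl to the trimethylsilyl ketene acetal F1.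
  - F1 rearranges on warming through the same chair to the racemic trimethylsilyl ester F2.
  - Mild hydrolysis gives the racemic acid, i.e. 14 together with its mirror image F3.
  - The racemate is taken through steps 8 and 9 as written, which produces in addition the mirror-image acid chloride F4, the mirror-image Weinreb amide F5 and the mirror-image ynone F6.
  - The catalyst-controlled transfer hydrogenation of step 10 then turns the two enantiomeric ynones into 20 and the (5R,6R,10S)-diastereomer F7, which are separated by chromatography.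
  - Absolute configuration then comes from the reduction catalyst and not from the rearrangement.

Step 14.
- Slow cross-coupling at the hindered trisubstituted iodide could let consumption of the aldehyde compete with formation of 25. It could also let carbopalladation of the neighbouring alkene or protodeboronation compete.
- Fallback, from 23 back to 25:
  - The same (boryl)methylzinc coupling is carried out before the aldehyde exists and gives the isolable allylboronate bis-TES ether F8.
  - The selective Swern oxidation of the primary TES ether (as in step 13) then liberates 25.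
  - 25 closes at or below room temperature to 26 and, after hydrolysis, 27.
  - Ring closure is then triggered by the oxidation, and palladium and zinc never meet the aldehyde.

Step 18.
- Reversible conjugate addition of DMAP to the activated Z-acyl donor could scramble the alkene geometry.
- The hindered C8 hydroxyl group could react too slowly to outrun this.
- Fallback, from 27 (and 30) back to 35:
  - 30 is cleaved with TFA to 2-(diphenoxyphosphoryl)propanoic acid F9.
  - F9 acylates 27 (DCC, DMAP, CH2Cl2) to the phosphonate ester F10.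
  - Deprotonation (NaH, THF, −78 °C) and addition of 31 then build the Z-alkene on the substrate by the same Z-selective Horner–Wadsworth–Emmons reaction.
  - No preformed Z-acid has to be activated.

**Further compounds**
F1 | step 7 | trimethylsilyl ketene acetal of 11 (side chain cis to the allyloxy oxygen) | CC[Si](CC)(CC)OCC/C(C)=C/CO/C(O[Si](C)(C)C)=C\C(=C)CO[Si](C)(C)C(C)(C)C
F2 | step 7 | racemic trimethylsilyl ester of the rearranged acid (enantiomer leading to 14 drawn) | C[Si](C)(C)OC(=O)[C@H](C(=C)CO[Si](C)(C)C(C)(C)C)[C@@](C)(C=C)CCO[Si](CC)(CC)CC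
F3 | step 7 | mirror image of 14 | OC(=O)[C@@H](C(=C)CO[Si](C)(C)C(C)(C)C)[C@](C)(C=C)CCO[Si](CC)(CC)CC
F4 | step 7 | mirror image of 15 | ClC(=O)[C@@H](C(=C)CO[Si](C)(C)C(C)(C)C)[C@](C)(C=C)CCO[Si](CC)(CC)CC
F5 | step 7 | mirror image of 16 | CON(C)C(=O)[C@@H](C(=C)CO[Si](C)(C)C(C)(C)C)[C@](C)(C=C)CCO[Si](CC)(CC)CC
F6 | step 7 | mirror image of 19 | CCOC(OCC)C#CC(=O)[C@@H](C(=C)CO[Si](C)(C)C(C)(C)C)[C@](C)(C=C)CCO[Si](CC)(CC)CC
F7 | step 7 | (5R,6R,10S)-propargylic alcohol, diastereomer of 20 | CCOC(OCC)C#C[C@H](O)[C@@H](C(=C)CO[Si](C)(C)C(C)(C)C)[C@](C)(C=C)CCO[Si](CC)(CC)CC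
F8 | step 14 | allylboronate bis-TES ether (23 with CH2Bpin in place of I) | CCOC(OCC)/C(CB1OC(C)(C)C(C)(C)O1)=C/[C@H](O[Si](CC)(CC)CC)[C@H](C(=C)CO[Si](C)(C)C(C)(C)C)[C@@](C)(C=C)CCO[Si](CC)(CC)CC
F9 | step 18 | 2-(diphenoxyphosphoryl)propanoic acid | CC(C(=O)O)P(=O)(Oc1ccccc1)Oc1ccccc1
F10 | step 18 | C8 2-(diphenoxyphosphoryl)propanoate of 27 | C=C[C@@]1(C)C[C@@H](OC(=O)C(C)P(=O)(Oc2ccccc2)Oc2ccccc2)[C@@H](C(=C)C(OCC)OCC)[C@H](O[Si](CC)(CC)CC)[C@@H]1C(=C)CO[Si](C)(C)C(C)(C)C
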